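Remark: isoflavone numbering is used throughout (ring A = C4a–C8a, ring C = the pyranone, ring B = C1'–C6' on C3; the C6 chain is C1''–C4'', the ring B chain C1'''–C4'''). The target structure encodes the R configuration at C2''.

## Analysis of the target

The target 19 is genistein carrying two C-bound five-carbon chains. Ring A (C4a–C8a) bears hydroxyls on C5 and C7, ring C is the pyranone, and ring B on C3 bears a hydroxyl on C4'. C3' carries a prenyl group and C6 carries an (R)-2-hydroxy-3-methylbut-3-enyl group, so the two chains have the same carbon count but differ in oxidation pattern. C2'' is the only stereocentre. It is a secondary allylic carbinol between a benzylic methylene and an isopropenyl group, has no neighbouring stereo-element, and must therefore be set by a reagent. The sensitive sites are the isopropenyl carbinol, which sits between two ortho phenols (O5, O7) and can cyclise or ionise under acid, the ring B ortho-prenylphenol, which cyclises to a chroman under acid, and the pyranone, which opens under strong aqueous base. The C5 hydroxyl is chelated to C4=O and reacts sluggishly. The difficulties are regiocontrol of C-alkylation (C6 against C8 on ring A, both flanked by two oxygens), keeping the two chains distinguishable, and one remote stereocentre. The strategy rests on a positional fact: ortho to O5 there are only C6 (with hydrogen) and the ring-fusion carbon C4a (without), and ortho to O4' there are C3' and C5', equivalent by rotation about C3–C1'. An allyl group that moves from O5 or O4' to an ortho carbon can therefore end only on the two carbons that carry chains in 19, and genistein already supplies every ring atom and oxygen.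

## Retrosynthetic reasoning

19 ⇒ 18. The last bonds cut are the three O–CH2 acetal bonds of the methoxymethyl (MOM) ethers on O5, O7 and O4' of 18. The phenols are released last because each interferes earlier: O7 and O4' as competing nucleophiles, O5 and O7 as neighbours of an epoxide. Acetal cleavage leaves C2'' untouched. The forward step must be mild enough to spare the isopropenyl carbinol and the prenyl group.

18 ⇒ 17 ⇒ 16. The C2'' hydroxyl and the C3''=C4'' alkene of 18 are read as the two ends of an opened epoxide. Reconnecting oxygen to C3'' and placing iodine on C4'' gives epoxy iodide 17, and exchanging iodine for hydroxyl gives epoxy alcohol 16. This transposition delivers the 1,1-disubstituted alkene regiospecifically. It also moves the stereochemical problem to the CH carbon of an epoxide whose C–O bond is never broken afterwards. The forward reaction is metal insertion into C–I followed by β-elimination.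

16 ⇒ 15. Removing the epoxide oxygen gives the (E)-allylic alcohol 15. A primary allylic alcohol is the substrate class for which the Sharpless asymmetric epoxidation gives a predictable absolute configuration. The directing hydroxyl also explains why the C6 chain alkene reacts and the ring B prenyl alkene does not. The forward step must deliver oxygen to the face that makes both epoxide carbons R.

15 ⇒ 14 ⇒ 12 + 13. Alcohol 15 comes from enal 14 by 1,2-reduction. The C2''=C3'' bond of 14 is cut in the cross-metathesis sense into the terminal allyl group of 12 and methacrolein 13. The cut is made here because, after the rearrangement, the only handle that separates the C6 chain from the ring B chain is alkene substitution (monosubstituted against trisubstituted). The forward reaction must engage only the monosubstituted alkene and give the E enal.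

12 ⇒ 10. Removing the MOM groups from O5 and O4' reveals 10, the product of the key step. Capping both phenols is needed before an epoxide is placed two atoms from ring A and before a titanium catalyst is used. MOM is chosen over silyl because the hindered, chelated O5 must be blocked as well, and all three acetals then fall in one final operation.

10 ⇒ 8 (through 9). This is the key disconnection. C6–C1'' and C3'–C1''' are cut and each three-carbon unit is returned, with allylic transposition, to the neighbouring oxygen: an allyl group on O5 and a 1,1-dimethylallyl group on O4'. Two C–C bonds are traded for two C–O bonds that are easy to make on the intact isoflavone. The positions are dictated by the ring substitution, and the two chains emerge different (allyl and prenyl), which the metathesis step needs. In the forward direction two thermal [3,3] shifts run in one operation, the tertiary ether first (giving 9), then the allyl ether.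

8 ⇒ 6 + 7, 6 ⇒ 2 + 5, 5 ⇒ 3 (through 4), 2 ⇒ 1. The three O–C bonds are cut in reverse order of phenol acidity. The chelated O5 is allylated last with allyl bromide 7. O4' receives the tertiary allyl group from carbonate 5, made from alcohol 3. The most acidic O7 is blocked first on genistein 1. This order lets each alkylation find only one reactive hydroxyl.

## Alternatives that were turned down

Alternative 1: Ring A is built around C6 by cutting C6–C7, C4a–C5 and C7–C8, which leads to cyclobutenone A2 and the chain-bearing siloxyalkyne A3. In the forward key step (Danheiser benzannulation) heating opens A2 to a vinylketene, which adds across A3. The new cyclobutenone opens again and the dienylketene closes by 6π-electrocyclisation to phenol A1. In its favour, the chain and its stereocentre are made beforehand on a small acyclic fragment and are built into ring A at C6 with no C6/C8 ambiguity. The three ring A oxygens emerge differentiated, and no step has to tell two alkenes apart. Against it, A1 is only ring A. C4a still carries hydrogen, so the pyranone and ring B must be added afterwards by acylation at C4a and a one-carbon closure. That acylation competes with C8, which is equally flanked by two oxygens, and it must be run beside an allylic silyl ether and a 1,1-disubstituted alkene that do not tolerate Friedel–Crafts acids. A3 also needs a multistep synthesis and is sensitive to heat and moisture. On regiochemical certainty at C6 this alternative is stronger than the chosen route. The chosen route offers instead a skeleton that is complete from the first step and a much shorter sequence, whereas this plan only moves the regiochemical question to C4a/C8.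

Alternative 2: C1''–C2'' and C2''–C3'' are both formed at a boron-bearing carbon, leading back to the ring A benzylboronic ester A5 of a C2-symmetric diol. In the forward key step (Matteson homologation) A5 takes up a dichloromethyl carbenoid and the benzyl group migrates to give an α-chloro boronic ester. An isopropenyl-metal nucleophile then displaces chloride through a second ate complex to give the secondary allylic boronic ester A4, whose C–B bond is later oxidised with retention. In its favour, stereocontrol by the diol is typically very high and substrate-independent, the chain is built directly, and the symmetric ring A fragment raises no regiochemical question at that stage. Against it, A4 again contains only ring A. After oxidation and protection the pyranone and the prenylated ring B must still be attached by acylation next to an acid-sensitive allylic system, and A5 itself needs benzylic functionalisation of a phloroglucinol derivative. In stereochemical reliability this alternative is at least as strong as the Sharpless step of the chosen route, and it avoids the two-alkene chemoselectivity problem. The chosen route offers in exchange a commercial starting material that already holds all three rings, and a far shorter sequence.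

Alternative 3: Ring A is cut at C7–C8 and C5–C6, giving the ring B-bearing pyranone ester A7 and the enantiopure γ-lactone A8. In the forward key step the C2 methyl of A7 is deprotonated by a lithium amide and acylated by the lactone carbonyl, which releases the C2'' alkoxide. A second deprotonation at C6 then closes the ring onto the ester (Dieckmann-type) and aromatises to A6. In its favour it is the most convergent plan: A6 is one protecting group from the target, the stereocentre arrives in a small lactone, ring A regiochemistry is unambiguous and no late oxidation-state changes are needed. Against it, the C6 carbanion must form beside the far more acidic C8 methylene between the new ketone and the pyranone, so a polyanion is required. The γ-hydroxy ketone from lactone opening can close to a lactol or revert. The pyranone is itself an electrophile towards amide bases at its unsubstituted ring carbon, the ester is flanked on both sides, and A7 and A8 each need several steps. If the annulation worked, this alternative would be shorter than the chosen route and stronger in convergence. The chosen route offers predictability in its place: every bond is made by a reaction with close analogy, and its uncertain step concerns only how cleanly two known rearrangements run in one operation, with a stepwise fallback at hand.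

Key step: step 5

## Route

Step 1
Reactants: 1 genistein
Product: 2 5-hydroxy-3-(4-hydroxyphenyl)-7-(methoxymethoxy)-4H-chromen-4-one (7-O-MOM-genistein)
Conditions: MOMCl (1.0 equiv), iPr2NEt (1.1 equiv), DMF, −10 → 0 °C
Reagents that add atoms: chloromethyl methyl ether (MOMCl), COCCl
Why: The C7 hydroxyl is para to the C4 carbonyl (a vinylogous acid) and is the most acidic phenol, so one equivalent of base should give mainly the C7 phenoxide, which is O-alkylated (Williamson-type etherification); the C5 hydroxyl is tied up in a hydrogen bond to C4=O and the C4' hydroxyl is a much weaker acid.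

Step 2
Reactants: 3 2-methylbut-3-en-2-ol
Product: 5 methyl 2-methylbut-3-en-2-yl carbonate, via lithium 2-methylbut-3-en-2-olate 4 (not isolated)
Conditions: n-BuLi, THF, −78 °C; ClCO2Me, −78 °C → rt
Reagents that add atoms: methyl chloroformate, COC(=O)Cl
Why: The hindered tertiary alcohol is deprotonated to its lithium alkoxide and acylated by the chloroformate (carbonate formation); a tertiary allylic carbonate is the standard ionisable partner for π-allyl chemistry.

Step 3
Reactants: 2 7-O-MOM-genistein; 5 methyl 2-methylbut-3-en-2-yl carbonate
Product: 6 5-hydroxy-7-(methoxymethoxy)-3-[4-(2-methylbut-3-en-2-yloxy)phenyl]-4H-chromen-4-one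
Conditions: Pd(PPh3)4 (2 mol%), 4 Å MS, THF, 0 °C → rt
Reagents that add atoms: none
Why: Zerovalent palladium ionises 5 with loss of CO2 to a 1,1-dimethyl-π-allyl complex and methoxide, which deprotonates the C4' phenol (decarboxylative Tsuji–Trost O-allylation). Under kinetic control at low temperature the phenoxide attacks the more substituted allyl terminus and gives the tertiary ether; the chelated C5 hydroxyl should not compete.

Step 4
Reactants: 6 the 4'-O-(1,1-dimethylallyl) ether; 7 allyl bromide
Product: 8 5-(allyloxy)-7-(methoxymethoxy)-3-[4-(2-methylbut-3-en-2-yloxy)phenyl]-4H-chromen-4-one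
Conditions: Cs2CO3, DMF, rt → 40 °C
Reagents that add atoms: none
Why: Cs2CO3 in DMF breaks the C5–OH···O=C4 hydrogen bond and the phenoxide is alkylated by the primary allylic bromide (Williamson etherification). The temperature stays well below that at which the tertiary allyl ether starts to rearrange.

Step 5
Reactants: 8 the 5-O-allyl 4'-O-(1,1-dimethylallyl) bis-ether
Product: 10 6-allyl-5-hydroxy-3-[4-hydroxy-3-(3-methylbut-2-enyl)phenyl]-7-(methoxymethoxy)-4H-chromen-4-one, via mono-rearranged 5-O-allyl-3'-prenyl phenol 9 (not isolated)
Conditions: PhNEt2 (degassed), Ar, 130 °C, then 200 °C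
Reagents that add atoms: none
Why: Two aromatic Claisen rearrangements run in sequence, each a [3,3]-sigmatropic shift through a chair-like six-membered transition state; the closest known reaction type is the thermal ortho-Claisen rearrangement of aryl allyl and aryl 1,1-dimethylallyl ethers used for C-allylation and C-prenylation of flavonoids. At about 130 °C the tertiary ether on O4' should shift first, and because the allyl unit is transposed, the 1,1-dimethylallyl group on oxygen arrives on C3' as a 3,3-dimethylallyl (prenyl) group; enolisation of the ortho-dienone gives phenol 9. At about 200 °C the O5 allyl ether follows, forming C6–C1'', and enolisation gives the chelated C5 hydroxyl of 10. No ring is closed and no stereocentre is formed. The step needs site selectivity on both rings: on ring A the only other ortho carbon, C4a, has no hydrogen, so a shift there is reversible and unproductive, and on ring B C3' and C5' are equivalent. Fast tautomerisation of the C6 dienone, helped by the amine solvent, should forestall a further Cope shift of the allyl group to C8. The basic medium also suppresses acid-catalysed cleavage of the tertiary ether and chroman formation from the new ortho-prenylphenol, and the C7 MOM ether is thermally inert and keeps O7 out of the reaction.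

Step 6
Reactants: 10 6-allyl-3'-prenyl-7-O-MOM-genistein
Product: 12 6-allyl-5,7-bis(methoxymethoxy)-3-[4-(methoxymethoxy)-3-(3-methylbut-2-enyl)phenyl]-4H-chromen-4-one, via disodium 5,4'-bis-phenoxide 11 (not isolated)
Conditions: NaH, DMF, 0 °C; MOMCl, 0 °C → rt
Reagents that add atoms: chloromethyl methyl ether (MOMCl), COCCl
Why: NaH converts both phenols, including the chelated C5 hydroxyl, into phenoxides that are O-alkylated (Williamson-type acetal formation). Both must be capped because a free ortho phenol would open the later epoxide intramolecularly and free phenols would bind the titanium catalyst.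

Step 7
Reactants: 12 the tris-MOM 6-allyl compound; 13 methacrolein (10 equiv)
Product: 14 (2E)-4-{5,7-bis(methoxymethoxy)-3-[4-(methoxymethoxy)-3-(3-methylbut-2-enyl)phenyl]-4-oxo-4H-chromen-6-yl}-2-methylbut-2-enal
Conditions: second-generation Hoveyda–Grubbs catalyst RuCl2(H2IMes)(=CH-C6H4-2-OiPr) (5 mol%), 1,4-benzoquinone (cat.), CH2Cl2, 40 °C
Reagents that add atoms: none
Why: In this olefin cross-metathesis the monosubstituted allyl alkene initiates readily on ruthenium and couples with excess methacrolein to the thermodynamically favoured (E)-trisubstituted enal, with loss of ethylene. The trisubstituted ring B prenyl alkene enters the cycle much more slowly, so the reaction is stopped once the terminal alkene is consumed; benzoquinone suppresses hydride-mediated double-bond migration.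

Step 8
Reactants: 14 the (E)-enal
Product: 15 6-[(2E)-4-hydroxy-3-methylbut-2-enyl]-5,7-bis(methoxymethoxy)-3-[4-(methoxymethoxy)-3-(3-methylbut-2-enyl)phenyl]-4H-chromen-4-one
Conditions: NaBH4, CeCl3·7H2O, MeOH/THF, −20 °C
Reagents that add atoms: none
Why: Luche reduction delivers hydride 1,2 to the enal carbonyl within minutes at low temperature and retains the alkene geometry; the pyranone carbonyl is a vinylogous ester and should not be reduced under these conditions.

Step 9
Reactants: 15 the (E)-allylic alcohol
Product: 16 6-{[(2R,3R)-3-(hydroxymethyl)-3-methyloxiran-2-yl]methyl}-5,7-bis(methoxymethoxy)-3-[4-(methoxymethoxy)-3-(3-methylbut-2-enyl)phenyl]-4H-chromen-4-one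
Conditions: Ti(OiPr)4 (10 mol%), D-(−)-diethyl tartrate (12 mol%), t-BuOOH (in decane), 4 Å MS, CH2Cl2, −20 °C
Reagents that add atoms: tert-butyl hydroperoxide, CC(C)(C)OO
Why: In the Sharpless asymmetric epoxidation the primary allylic alcohol binds to the titanium–tartrate complex, which delivers the peroxide oxygen to one alkene face. D-(−)-diethyl tartrate is expected to give the epoxide with both ring carbons R, the mirror image of the (2S,3S) epoxides that L-(+)-tartrate gives with (E)-allylic alcohols, and this fixes the future C2'' as R. The ring B prenyl alkene has no coordinating hydroxyl and should not be epoxidised.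

Step 10
Reactants: 16 the (2R,3R)-epoxy alcohol
Product: 17 6-{[(2R,3S)-3-(iodomethyl)-3-methyloxiran-2-yl]methyl}-5,7-bis(methoxymethoxy)-3-[4-(methoxymethoxy)-3-(3-methylbut-2-enyl)phenyl]-4H-chromen-4-one
Conditions: PPh3, I2, imidazole (reagent preformed), CH2Cl2, 0 °C
Reagents that add atoms: iodine, II
Why: In this Appel-type iodination the phosphonium iodide reagent activates the primary hydroxyl as an alkoxyphosphonium ion, which iodide displaces by SN2, while imidazole keeps the medium non-acidic so the epoxide stays closed. Neither epoxide carbon reacts; the quaternary carbon changes descriptor from R to S only because CH2I outranks the ring carbon.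

Step 11
Reactants: 17 the epoxy iodide
Product: 18 6-[(2R)-2-hydroxy-3-methylbut-3-enyl]-5,7-bis(methoxymethoxy)-3-[4-(methoxymethoxy)-3-(3-methylbut-2-enyl)phenyl]-4H-chromen-4-one
Conditions: Zn dust, EtOH, 70 °C; then H2O
Reagents that add atoms: none
Why: Zinc inserts into the C–I bond and the organozinc undergoes β-elimination, opening the epoxide at the quaternary carbon (reductive ring opening of a 2,3-epoxy iodide). The C2''–O bond is not touched, so the R configuration from step 9 is carried into the secondary allylic alcohol and C3''=C4'' forms regiospecifically.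

Step 12
Reactants: 18 the tris-MOM ether of the target
Product: 19 5,7-dihydroxy-3-[4-hydroxy-3-(3-methylbut-2-enyl)phenyl]-6-[(2R)-2-hydroxy-3-methylbut-3-enyl]-4H-chromen-4-one (target)
Conditions: HCl (ca. 1 M in MeOH), MeOH/THF, rt
Reagents that add atoms: none
Why: Acid-catalysed acetal exchange with methanol removes the three aryl MOM ethers as dimethoxymethane. Dilute acid at room temperature is chosen to stay below the threshold for addition of a phenol to the isopropenyl or prenyl alkene and for ionisation of the allylic alcohol; C2'' is not involved.

## Compound list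

1 | genistein (5,7-dihydroxy-3-(4-hydroxyphenyl)-4H-chromen-4-one) | O=c1c(-c2ccc(O)cc2)coc2cc(O)cc(O)c12 | starting material
2 | 7-O-(methoxymethyl)genistein | O=c1c(-c2ccc(O)cc2)coc2cc(OCOC)cc(O)c12 | intermediate
3 | 2-methylbut-3-en-2-ol | CC(C)(O)C=C | starting material
4 | lithium 2-methylbut-3-en-2-olate (not isolated) | [Li+].CC(C)([O-])C=C | intermediate
5 | methyl 2-methylbut-3-en-2-yl carbonate | COC(=O)OC(C)(C)C=C | intermediate
6 | 4'-O-(1,1-dimethylallyl)-7-O-(methoxymethyl)genistein | O=c1c(-c2ccc(OC(C)(C)C=C)cc2)coc2cc(OCOC)cc(O)c12 | intermediate
7 | allyl bromide | C=CCBr | starting material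
8 | 5-O-allyl-4'-O-(1,1-dimethylallyl)-7-O-(methoxymethyl)genistein | C=CCOc1cc(OCOC)cc2occ(-c3ccc(OC(C)(C)C=C)cc3)c(=O)c12 | intermediate
9 | 5-O-allyl-3'-prenyl-7-O-(methoxymethyl)genistein (4'-OH free; not isolated) | C=CCOc1cc(OCOC)cc2occ(-c3ccc(O)c(CC=C(C)C)c3)c(=O)c12 | intermediate
10 | 6-allyl-3'-prenyl-7-O-(methoxymethyl)genistein (5-OH and 4'-OH free) | C=CCc1c(OCOC)cc2occ(-c3ccc(O)c(CC=C(C)C)c3)c(=O)c2c1O | intermediate
11 | disodium 5,4'-bis-phenoxide of 10 (not isolated) | C=CCc1c(OCOC)cc2occ(-c3ccc([O-])c(CC=C(C)C)c3)c(=O)c2c1[O-].[Na+].[Na+] | intermediate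
12 | 6-allyl-3'-prenyl-5,7,4'-tri-O-(methoxymethyl)genistein | C=CCc1c(OCOC)cc2occ(-c3ccc(OCOC)c(CC=C(C)C)c3)c(=O)c2c1OCOC | intermediate
13 | methacrolein | C=C(C)C=O | starting material
14 | (E)-enal: 6-[(2E)-3-methyl-4-oxobut-2-enyl]-3'-prenyl-5,7,4'-tri-O-(methoxymethyl)genistein | O=C/C(C)=C/Cc1c(OCOC)cc2occ(-c3ccc(OCOC)c(CC=C(C)C)c3)c(=O)c2c1OCOC | intermediate
15 | (E)-allylic alcohol: 6-[(2E)-4-hydroxy-3-methylbut-2-enyl]-3'-prenyl-5,7,4'-tri-O-(methoxymethyl)genistein | OC/C(C)=C/Cc1c(OCOC)cc2occ(-c3ccc(OCOC)c(CC=C(C)C)c3)c(=O)c2c1OCOC | intermediate
16 | epoxy alcohol, both epoxide carbons R: 6-{[(2R,3R)-3-(hydroxymethyl)-3-methyloxiran-2-yl]methyl}-3'-prenyl-5,7,4'-tri-O-(methoxymethyl)genistein | OC[C@@]1(C)O[C@@H]1Cc2c(OCOC)cc3occ(-c4ccc(OCOC)c(CC=C(C)C)c4)c(=O)c3c2OCOC | intermediate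
17 | epoxy iodide: 6-{[(2R,3S)-3-(iodomethyl)-3-methyloxiran-2-yl]methyl}-3'-prenyl-5,7,4'-tri-O-(methoxymethyl)genistein | IC[C@@]1(C)O[C@@H]1Cc2c(OCOC)cc3occ(-c4ccc(OCOC)c(CC=C(C)C)c4)c(=O)c3c2OCOC | intermediate
18 | 6-[(2R)-2-hydroxy-3-methylbut-3-enyl]-3'-prenyl-5,7,4'-tri-O-(methoxymethyl)genistein | C=C(C)[C@H](O)Cc1c(OCOC)cc2occ(-c3ccc(OCOC)c(CC=C(C)C)c3)c(=O)c2c1OCOC | intermediate
19 | 6-[(2R)-2-hydroxy-3-methylbut-3-enyl]-3'-prenylgenistein (CNP0138374.1) | C=C(C)[C@H](O)Cc1c(O)cc2occ(-c3ccc(O)c(CC=C(C)C)c3)c(=O)c2c1O | target

## Step count and least certain steps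

Total: 12 steps. Longest linear sequence: 11 steps (steps 1 and 3–12 from genistein 1); step 2 is a one-step side branch.

Step 5 (key step). The most likely failure is an unclean second stage. At about 200 °C the ring B ortho-prenylphenol released in the first stage may add across its own alkene, or the tertiary ether may fragment by loss of the C5 unit before it rearranges if the first stage is not complete. The cause is that one rearrangement needs about 70 °C more than the other while a reactive phenol is already present. The fallback separates the two shifts and caps the ring B phenol in between; it sets out from 6 and comes back at 12. Compound 6 alone is heated at about 130 °C in PhNEt2 to give 3'-prenyl-7-O-(methoxymethyl)genistein F1. Its C4' hydroxyl is capped selectively with MOMCl and iPr2NEt in CH2Cl2 (the chelated C5 hydroxyl does not react) to give 3'-prenyl-7,4'-di-O-(methoxymethyl)genistein F2. Allylation of O5 with 7 and Cs2CO3 in DMF gives 5-O-allyl-3'-prenyl-7,4'-di-O-(methoxymethyl)genistein F3. A single Claisen rearrangement at about 200 °C in PhNEt2 gives 6-allyl-3'-prenyl-7,4'-di-O-(methoxymethyl)genistein F4. NaH and MOMCl then give 12.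

Step 7. The ring B prenyl alkene may enter the metathesis cycle and lose its isopropylidene end, above all once the terminal alkene is used up, and the allyl double bond may migrate into conjugation with ring A through ruthenium hydrides. Both follow from two alkenes of different but not infinitely different reactivity sharing one catalyst. The fallback runs the metathesis before ring B carries a prenyl group and gives up the single-operation double rearrangement; it sets out from 2 and comes back at 14.
- Silylation of the C4' hydroxyl of 2 (iPr3SiCl, imidazole, DMF) gives 4'-O-(triisopropylsilyl)-7-O-(methoxymethyl)genistein F5.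
- Allylation of O5 (7, K2CO3, acetone, reflux) gives 5-O-allyl-4'-O-(triisopropylsilyl)-7-O-(methoxymethyl)genistein F6.
- Claisen rearrangement at about 200 °C in PhNEt2 gives 6-allyl-4'-O-(triisopropylsilyl)-7-O-(methoxymethyl)genistein F7.
- NaH and MOMCl give 6-allyl-4'-O-(triisopropylsilyl)-5,7-di-O-(methoxymethyl)genistein F8.
- Cross-metathesis with 13 under the conditions of step 7, now with no second alkene present, gives 6-[(2E)-3-methyl-4-oxobut-2-enyl]-4'-O-(triisopropylsilyl)-5,7-di-O-(methoxymethyl)genistein F9.
- Bu4NF buffered with AcOH gives 6-[(2E)-3-methyl-4-oxobut-2-enyl]-5,7-di-O-(methoxymethyl)genistein F10.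
- O-Alkylation with 5 and Pd(PPh3)4 as in step 3 gives 4'-O-(1,1-dimethylallyl)-6-[(2E)-3-methyl-4-oxobut-2-enyl]-5,7-di-O-(methoxymethyl)genistein F11.
- Heating at about 130 °C in xylene gives 6-[(2E)-3-methyl-4-oxobut-2-enyl]-3'-prenyl-5,7-di-O-(methoxymethyl)genistein F12.
- MOMCl and iPr2NEt then give 14.

Step 12. Protic acid may add the O5 or O7 phenol to the isopropenyl alkene (ring closure onto C3''), add the O4' phenol to the prenyl alkene, or ionise the allylic C2''–O bond. The cause is that the slowest acetal to leave, on electron-rich ring B, sets the acid exposure for the whole molecule. The fallback replaces protic hydrolysis by a buffered, aprotic silyl exchange; it sets out from 18 and comes back at 19. Me3SiOTf with 2,2'-bipyridyl in CH2Cl2 at 0 °C converts each aryl MOM ether into an aryl trimethylsilyl ether and silylates the alcohol, giving the 5,7,4',2''-tetrakis-O-(trimethylsilyl) derivative of the target F13. This is not isolated and is cleaved to 19 by K2CO3 in MeOH at 0 °C.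

Step 1. Over-alkylation at O4' (and loss of material as the bis-ether) may occur because the chloromethyl ether is reactive enough to capture the small equilibrium share of the C4' phenoxide. The fallback differentiates the phenols through esters; it sets out from 1 and comes back at 2. Ac2O and pyridine give 5,7,4'-tri-O-acetylgenistein F14. PhSH and imidazole in N-methylpyrrolidone remove only the C7 acetate, the ester of the most acidic phenol, giving 5,4'-di-O-acetylgenistein F15. MOMCl and iPr2NEt give 5,4'-di-O-acetyl-7-O-(methoxymethyl)genistein F16, and K2CO3 in MeOH then gives 2.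

Step 3. Zerovalent palladium may re-ionise the tertiary ether and equilibrate it to the linear prenyl ether, which would later rearrange to the wrong (reverse-prenyl) chain; the branched ether is only the kinetic product. The fallback builds the tertiary ether without a π-allyl intermediate; it sets out from 2 and comes back at 6. 3-Chloro-3-methylbut-1-yne with CuCl2·2H2O (catalytic) and DBU in MeCN at 0 °C gives 4'-O-(1,1-dimethylprop-2-ynyl)-7-O-(methoxymethyl)genistein F17. Semi-hydrogenation (H2, Pd/CaCO3 poisoned with Pb(OAc)2, quinoline, EtOAc) then gives 6; no other alkene is present at this stage.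

## Further compounds

F1 | step 5 | 3'-prenyl-7-O-(methoxymethyl)genistein | O=c1c(-c2ccc(O)c(CC=C(C)C)c2)coc2cc(OCOC)cc(O)c12
F2 | step 5 | 3'-prenyl-7,4'-di-O-(methoxymethyl)genistein | O=c1c(-c2ccc(OCOC)c(CC=C(C)C)c2)coc2cc(OCOC)cc(O)c12
F3 | step 5 | 5-O-allyl-3'-prenyl-7,4'-di-O-(methoxymethyl)genistein | C=CCOc1cc(OCOC)cc2occ(-c3ccc(OCOC)c(CC=C(C)C)c3)c(=O)c12
F4 | step 5 | 6-allyl-3'-prenyl-7,4'-di-O-(methoxymethyl)genistein | C=CCc1c(OCOC)cc2occ(-c3ccc(OCOC)c(CC=C(C)C)c3)c(=O)c2c1O
F5 | step 7 | 4'-O-(triisopropylsilyl)-7-O-(methoxymethyl)genistein | O=c1c(-c2ccc(O[Si](C(C)C)(C(C)C)C(C)C)cc2)coc2cc(OCOC)cc(O)c12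
F6 | step 7 | 5-O-allyl-4'-O-(triisopropylsilyl)-7-O-(methoxymethyl)genistein | C=CCOc1cc(OCOC)cc2occ(-c3ccc(O[Si](C(C)C)(C(C)C)C(C)C)cc3)c(=O)c12
F7 | step 7 | 6-allyl-4'-O-(triisopropylsilyl)-7-O-(methoxymethyl)genistein | C=CCc1c(OCOC)cc2occ(-c3ccc(O[Si](C(C)C)(C(C)C)C(C)C)cc3)c(=O)c2c1O
F8 | step 7 | 6-allyl-4'-O-(triisopropylsilyl)-5,7-di-O-(methoxymethyl)genistein | C=CCc1c(OCOC)cc2occ(-c3ccc(O[Si](C(C)C)(C(C)C)C(C)C)cc3)c(=O)c2c1OCOC
F9 | step 7 | 6-[(2E)-3-methyl-4-oxobut-2-enyl]-4'-O-(triisopropylsilyl)-5,7-di-O-(methoxymethyl)genistein | O=C/C(C)=C/Cc1c(OCOC)cc2occ(-c3ccc(O[Si](C(C)C)(C(C)C)C(C)C)cc3)c(=O)c2c1OCOC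
F10 | step 7 | 6-[(2E)-3-methyl-4-oxobut-2-enyl]-5,7-di-O-(methoxymethyl)genistein | O=C/C(C)=C/Cc1c(OCOC)cc2occ(-c3ccc(O)cc3)c(=O)c2c1OCOC
F11 | step 7 | 4'-O-(1,1-dimethylallyl)-6-[(2E)-3-methyl-4-oxobut-2-enyl]-5,7-di-O-(methoxymethyl)genistein | O=C/C(C)=C/Cc1c(OCOC)cc2occ(-c3ccc(OC(C)(C)C=C)cc3)c(=O)c2c1OCOC
F12 | step 7 | 6-[(2E)-3-methyl-4-oxobut-2-enyl]-3'-prenyl-5,7-di-O-(methoxymethyl)genistein | O=C/C(C)=C/Cc1c(OCOC)cc2occ(-c3ccc(O)c(CC=C(C)C)c3)c(=O)c2c1OCOC
F13 | step 12 | 5,7,4',2''-tetrakis-O-(trimethylsilyl) derivative of the target, (R) at C2'' | C=C(C)[C@H](O[Si](C)(C)C)Cc1c(O[Si](C)(C)C)cc2occ(-c3ccc(O[Si](C)(C)C)c(CC=C(C)C)c3)c(=O)c2c1O[Si](C)(C)C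
F14 | step 1 | 5,7,4'-tri-O-acetylgenistein | CC(=O)Oc1ccc(-c2coc3cc(OC(C)=O)cc(OC(C)=O)c3c2=O)cc1
F15 | step 1 | 5,4'-di-O-acetylgenistein | CC(=O)Oc1ccc(-c2coc3cc(O)cc(OC(C)=O)c3c2=O)cc1
F16 | step 1 | 5,4'-di-O-acetyl-7-O-(methoxymethyl)genistein | CC(=O)Oc1ccc(-c2coc3cc(OCOC)cc(OC(C)=O)c3c2=O)cc1
F17 | step 3 | 4'-O-(1,1-dimethylprop-2-ynyl)-7-O-(methoxymethyl)genistein | O=c1c(-c2ccc(OC(C)(C)C#C)cc2)coc2cc(OCOC)cc(O)c12
A1 | alternative 1 | ring A phenol: 2-[(2R)-2-(tert-butyldimethylsilyloxy)-3-methylbut-3-enyl]-5-(4-methoxybenzyloxy)-3-(triisopropylsilyloxy)phenol | C=C(C)[C@H](O[Si](C)(C)C(C)(C)C)Cc1c(O)cc(OCc2ccc(OC)cc2)cc1O[Si](C(C)C)(C(C)C)C(C)C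
A2 | alternative 1 | 3-(4-methoxybenzyloxy)cyclobut-2-en-1-one | O=C1C=C(OCc2ccc(OC)cc2)C1
A3 | alternative 1 | (3R)-3-(tert-butyldimethylsilyloxy)-2-methyl-6-(triisopropylsilyloxy)hex-1-en-5-yne | C=C(C)[C@H](O[Si](C)(C)C(C)(C)C)CC#CO[Si](C(C)C)(C(C)C)C(C)C
A4 | alternative 2 | secondary allylic boronic ester: (4R,5R)-4,5-dicyclohexyl-2-{1-[2,6-bis(methoxymethoxy)-4-(triisopropylsilyloxy)phenyl]-3-methylbut-3-en-2-yl}-1,3,2-dioxaborolane | C=C(C)[C@H](B3O[C@H](C2CCCCC2)[C@@H](C2CCCCC2)O3)Cc1c(OCOC)cc(O[Si](C(C)C)(C(C)C)C(C)C)cc1OCOC
A5 | alternative 2 | benzylboronic ester: (4R,5R)-4,5-dicyclohexyl-2-{[2,6-bis(methoxymethoxy)-4-(triisopropylsilyloxy)phenyl]methyl}-1,3,2-dioxaborolane | COCOc1cc(O[Si](C(C)C)(C(C)C)C(C)C)cc(OCOC)c1CB1O[C@H](C2CCCCC2)[C@@H](C2CCCCC2)O1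
A6 | alternative 3 | 4'-O-(methoxymethyl) ether of the target | C=C(C)[C@H](O)Cc1c(O)cc2occ(-c3ccc(OCOC)c(CC=C(C)C)c3)c(=O)c2c1O
A7 | alternative 3 | methyl 5-[4-(methoxymethoxy)-3-(3-methylbut-2-enyl)phenyl]-2-methyl-4-oxo-4H-pyran-3-carboxylate | COC(=O)c1c(C)occ(-c2ccc(OCOC)c(CC=C(C)C)c2)c1=O
A8 | alternative 3 | (5R)-5-(prop-1-en-2-yl)oxolan-2-one | C=C(C)[C@H]1CCC(=O)O1
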